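**Retrosynthetic overview**
1. Late stage: the target comes from a briarane pentaol by triacetylation, dehydration of the C5 carbinol to the 5(16)-alkene, and α-face epoxidation of the 11(20)-alkene.
2. Key step: the six- and ten-membered rings form together by transannular C1–C10 closure (cembrane C8–C3, the cembrane-to-briarane bond) of a 14-membered 1,2-epoxy-cembranolide. A C1 radical generated by trivalent titanium makes the bond, and the sequence ends at the exocyclic alkene.
3. The 14-membered carbocycle is closed before that, at C9–C10, by alkenylchromium addition to an α-hydroxy aldehyde.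
4. Earlier steps: chlorolactonisation gives the γ-lactone with C6-Cl and C7-O, asymmetric epoxidation gives the C1–C2 oxirane, and a catalytic aldol on an alkynyl α-keto ester sets C8 and C17.
5. Ring order: oxirane, γ-lactone, 14-ring, 6/10 bicycle, spiro-oxirane. The carbons come from dehydrolinalool, dimethyl oxalate, tert-butyl propanoate and but-3-yn-1-ol (plus one methyl from Me3Al).

Assumption and labels: C1–C20 are the briarane numbers of the target (C1 quaternary with Me-15; C5=C16; C6-Cl; C7-O/C19 lactone; C8-OH; C11/C20 oxirane; C17 with Me-18); racemic 6 is used, so the C5 carbinol centre, which step 15 erases, is carried as an epimer pair and left unassigned in the SMILES of 8–21.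

**Route**

Step 1
Reactants: 1 but-3-yn-1-ol
Product: 2 (E)-4-bromo-3-methylbut-3-en-1-ol
Conditions: Me3Al (3 equiv), Cp2ZrCl2 (25 mol %), CH2Cl2, 0 °C to rt; then NBS, THF, −30 °C; aq. K2CO3
Reagents that add atoms: trimethylaluminium C[Al](C)C; N-bromosuccinimide O=C1CCC(=O)N1Br
Why: Zirconium-catalysed carboalumination (Negishi type) adds Me and Al syn across the alkyne with Al at the terminus, and bromodealumination with retention gives only the E-bromoalkene that becomes C10=C11(C20).

Step 2
Reactants: 2 (E)-4-bromo-3-methylbut-3-en-1-ol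
Product: 3 (E)-1-bromo-4-iodo-2-methylbut-1-ene
Conditions: I2, PPh3, imidazole, CH2Cl2, 0 °C
Reagents that add atoms: iodine II
Why: Appel-type iodination goes by SN2 on the primary alkoxyphosphonium salt and leaves the bromoalkene untouched.

Step 3
Reactants: 4 tert-butyl propanoate
Product: 5 (E)-1-tert-butoxy-1-(trimethylsilyloxy)prop-1-ene
Conditions: LDA, THF, −78 °C; TMSCl, −78 °C to rt
Reagents that add atoms: chlorotrimethylsilane C[Si](C)(C)Cl
Why: Kinetic ester enolisation and O-silylation give the silyl ketene acetal, whose geometry matters little because the following aldol is stereoconvergent.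

Step 4
Reactants: 6 (±)-dehydrolinalool (3,7-dimethyloct-6-en-1-yn-3-ol); 7 dimethyl oxalate
Product: 8 methyl 5-hydroxy-5,9-dimethyl-2-oxodec-8-en-3-ynoate
Conditions: 6, n-BuLi (2.1 equiv), THF, −78 °C; cannulate into 7 (3 equiv), THF, −78 °C; AcOH quench
Reagents that add atoms: none
Why: Acylation of the lithium acetylide by one ester group of excess oxalate stops at the tetrahedral adduct at −78 °C and gives the chelating alkynyl α-keto ester (C7–C8 bond).

Step 5
Reactants: 8 methyl 5-hydroxy-5,9-dimethyl-2-oxodec-8-en-3-ynoate; 5 (E)-1-tert-butoxy-1-(trimethylsilyloxy)prop-1-ene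
Product: 10 4-tert-butyl 1-methyl (2S,3R)-2-hydroxy-2-(3-hydroxy-3,7-dimethyloct-6-en-1-ynyl)-3-methylbutanedioate, via C8 trimethylsilyl ether 9 (not isolated)
Conditions: Cu(OTf)2 (10 mol %), (R,R)-t-Bu-box (11 mol %), THF, −78 °C; then 1 M HCl, THF, 0 °C
Reagents that add atoms: none
Why: In this catalytic enantioselective Mukaiyama aldol addition the square-planar Cu–bis(oxazoline) chelate of the 1,2-dicarbonyl exposes one ketone face and the open transition state gives the syn adduct, which sets C8 and C17.

Step 6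
Reactants: 10 alkynyl aldol adduct
Product: 11 4-tert-butyl 1-methyl (2R,3R)-2-hydroxy-2-[(1E)-3-hydroxy-3,7-dimethylocta-1,6-dienyl]-3-methylbutanedioate
Conditions: CrSO4 (4 equiv), DMF–H2O, N2, rt
Reagents that add atoms: none
Why: Hydroxyl-assisted trans-reduction of the 2-yne-1,4-diol by divalent chromium (two electron transfers with protonation) gives the E-alkene, and the esters and the trisubstituted alkene are inert.

Step 7
Reactants: 11 E-alkene diester
Product: 13 4-tert-butyl 1-methyl (2R,3R)-2-hydroxy-2-[(1E,6E)-3-hydroxy-3,7-dimethyl-8-oxoocta-1,6-dienyl]-3-methylbutanedioate, via allylic alcohol 12 (not isolated)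
Conditions: SeO2 (30 mol %), t-BuOOH (2.5 equiv), CH2Cl2, 0 °C to rt; filter; MnO2, CH2Cl2, rt
Reagents that add atoms: tert-butyl hydroperoxide CC(C)(C)OO
Why: Riley allylic oxidation (ene reaction then [2,3]-shift) attacks only the E-methyl of the isopropylidene group because the C6=C7 alkene has no allylic hydrogen, and MnO2 takes the allylic alcohol on to the E-enal (C14).

Step 8
Reactants: 13 E-enal; 3 (E)-1-bromo-4-iodo-2-methylbut-1-ene
Product: 15 seco-cembranoid (14S)-allylic alcohol (8R;14S;17R; 10-bromo-10E-ene; 1E-ene; 6E-ene; C9 methyl ester; C19 tert-butyl ester), via dialkylzinc 14 (not isolated)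
Conditions: 3, Et2Zn, CuI (0.3 mol %), neat, 50 °C, then vacuum; (1R,2R)-C6H10(NHSO2CF3)2 (8 mol %), Ti(OiPr)4, toluene, −20 °C; add 13; aq. NH4Cl/HCl
Reagents that add atoms: none
Why: Iodine–zinc exchange makes the functionalised dialkylzinc without touching the bromoalkene, and the Ti–bis(sulfonamide)-catalysed enantioselective 1,2-addition to the α-methyl enal forms C13–C14 and sets C14 as S under catalyst control.

Step 9
Reactants: 15 seco-cembranoid (14S)-allylic alcohol
Product: 16 (1S;2S;14S)-1,2-epoxy-14-ol (8R;17R; other groups as in 15)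
Conditions: Ti(OiPr)4 (10 mol %), L-(+)-DIPT (12 mol %), t-BuOOH, 4 Å MS, CH2Cl2, −20 °C
Reagents that add atoms: tert-butyl hydroperoxide CC(C)(C)OO
Why: This is a matched Sharpless asymmetric epoxidation, in which the S secondary allylic alcohol is the fast-reacting enantiomer with L-(+)-tartrate and gives the erythro epoxy alcohol, setting C2 as S, while the hindered tertiary allylic alcohols do not direct.

Step 10
Reactants: 16 epoxy alcohol methyl ester
Product: 17 α-hydroxy aldehyde (C9 formyl; 1S;2S;8R;14S;17R; C19 tert-butyl ester kept)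
Conditions: i-Bu2AlH (4.5 equiv), CH2Cl2, −78 °C; MeOH, then Rochelle salt
Reagents that add atoms: none
Why: In this partial ester reduction the C8–O–Al chelate activates only the adjacent methyl ester and holds the tetrahedral adduct until work-up, and the hindered tert-butyl ester and the oxirane survive at −78 °C.

Step 11
Reactants: 17 α-hydroxy aldehyde
Product: 18 6-chloro-7,19-olide aldehyde (1S;2S;6R;7R;8S;14S;17R)
Conditions: NCS (1.2 equiv), Ph3P=S (10 mol %), NaHCO3, CH2Cl2, 0 °C
Reagents that add atoms: N-chlorosuccinimide O=C1CCC(=O)N1Cl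
Why: In this halolactonisation the chloriranium ion on the only nucleophilic alkene is opened 5-exo and anti by the tert-butyl ester carbonyl with loss of isobutene, so the E-alkene gives the anti C6-Cl/C7-O pair, and the allylic 8-OH steers attack so that the C6 chain ends cis to 8-OH and trans to the bulkier C9.

Step 12
Reactants: 18 6-chloro-7,19-olide aldehyde
Product: 19 14-membered 1,2-epoxy-cembranolide (1S;2S;6R;7R;8R;9S;14S;17R; 10E-ene; 5,8,9,14-tetraol)
Conditions: CrCl2 (8 equiv), NiCl2 (5 mol %), DMSO–THF, 2 mM (syringe pump), rt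
Reagents that add atoms: none
Why: In this Nozaki–Hiyama–Kishi macrocyclisation nickel-catalysed formation of the alkenylchromium keeps the E geometry and its chemoselective addition to the aldehyde closes the cembrane ring, with attack on the C8-alkoxide-chelated aldehyde from the C17 side expected to give 9S.

Step 13
Reactants: 19 14-membered 1,2-epoxy-cembranolide
Product: 20 briarane pentaol (6-chloro-2,5,8,9,14-pentahydroxybriar-11(20)-en-7,19-olide; 1R;2S;6R;7R;8R;9S;10S;14S;17R)
Conditions: Cp2TiCl2 (2.5 equiv), Mn dust (8 equiv), THF, rt (green Cp2TiCl); 19 added over 4 h, 5 mM; aq. NaH2PO4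
Reagents that add atoms: none
Why: Proposed new method: Cp2TiCl (trivalent titanium) opens the trisubstituted oxirane homolytically to the tertiary C1 radical with C2–O–Ti, which has only one alkene in reach and closes 6-endo across the ring onto C10, anti to the bulky titanoxy group and anti to C8 in the allylic-strain-minimised C9 rotamer (chair; C2 and C9 equatorial; Me-15 and H-10 trans-diaxial; small 14-OH axial), and the tertiary C11 radical then loses a C20 hydrogen to a second Cp2TiCl to give the exocyclic alkene, so C1 and C10 are set in the cembrane-to-briarane bond formation; the closest known reaction type is the titanocene-mediated radical cyclisation of epoxypolyprenes and its transannular variant on ten-membered epoxygermacranolides.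

Step 14
Reactants: 20 briarane pentaol
Product: 21 2,9,14-triacetate (5-OH and 8-OH free)
Conditions: Ac2O, pyridine, DMAP (cat.), rt
Reagents that add atoms: acetic anhydride CC(=O)OC(C)=O
Why: Nucleophile-catalysed acetylation esterifies the three secondary alcohols, while the tertiary 5-OH and the very hindered 8-OH stay free.

Step 15
Reactants: 21 2,9,14-triacetate
Product: 22 2,9,14-triacetoxy-6-chloro-8-hydroxybriara-5(16),11(20)-dien-7,19-olide
Conditions: SOCl2 (1.5 equiv), pyridine, CH2Cl2, −40 to 0 °C
Reagents that add atoms: none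
Why: In this E2-type dehydration through the chlorosulfite the β-chlorine disfavours ionisation, the crowded 8-OH is not sulfinylated, and pyridine removes the most accessible C16 hydrogen (Hofmann orientation), so both C5 epimers converge on the 5(16)-alkene without touching C6.

Step 16
Reactants: 22 5(16),11(20)-diene
Product: 23 target CNP0104093.1 (1S,2S,6S,7R,8R,9S,10S,11R,14S,17R)
Conditions: mCPBA (1.1 equiv), NaHCO3, CH2Cl2, 0 °C
Reagents that add atoms: 3-chloroperoxybenzoic acid OOC(=O)c1cccc(Cl)c1
Why: In this Prilezhaev epoxidation the 5(16)-alkene is deactivated by the allylic chlorine, and the peracid reaches the 11(20)-alkene from the α face because axial Me-15 blocks the β face, which sets C11 as R.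

**Compound list**
1 | but-3-yn-1-ol | C#CCCO | starting material
2 | (E)-4-bromo-3-methylbut-3-en-1-ol | Br/C=C(C)/CCO | intermediate
3 | (E)-1-bromo-4-iodo-2-methylbut-1-ene | Br/C=C(C)/CCI | intermediate
4 | tert-butyl propanoate | CCC(=O)OC(C)(C)C | starting material
5 | (E)-1-tert-butoxy-1-(trimethylsilyloxy)prop-1-ene | C/C=C(\OC(C)(C)C)O[Si](C)(C)C | intermediate
6 | (±)-dehydrolinalool | CC(C)=CCCC(C)(O)C#C | starting material
7 | dimethyl oxalate | COC(=O)C(=O)OC | starting material
8 | methyl 5-hydroxy-5,9-dimethyl-2-oxodec-8-en-3-ynoate | CC(C)=CCCC(C)(O)C#CC(=O)C(=O)OC | intermediate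
9 | C8 trimethylsilyl ether of 10 | CC(C)=CCCC(C)(O)C#C[C@](O[Si](C)(C)C)(C(=O)OC)[C@@H](C)C(=O)OC(C)(C)C | intermediate
10 | alkynyl aldol adduct (2S,3R-butanedioate; C8, C17 set) | CC(C)=CCCC(C)(O)C#C[C@](O)(C(=O)OC)[C@@H](C)C(=O)OC(C)(C)C | intermediate
11 | E-alkene diester (2R,3R) | CC(C)=CCCC(C)(O)/C=C/[C@](O)(C(=O)OC)[C@@H](C)C(=O)OC(C)(C)C | intermediate
12 | C14 allylic alcohol | OC/C(C)=C/CCC(C)(O)/C=C/[C@](O)(C(=O)OC)[C@@H](C)C(=O)OC(C)(C)C | intermediate
13 | C14 E-enal | O=C/C(C)=C/CCC(C)(O)/C=C/[C@](O)(C(=O)OC)[C@@H](C)C(=O)OC(C)(C)C | intermediate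
14 | bis[(E)-4-bromo-3-methylbut-3-enyl]zinc | Br/C=C(C)/CC[Zn]CC/C(C)=C/Br | intermediate
15 | seco-cembranoid (14S)-allylic alcohol | Br/C=C(C)/CC[C@H](O)/C(C)=C/CCC(C)(O)/C=C/[C@](O)(C(=O)OC)[C@@H](C)C(=O)OC(C)(C)C | intermediate
16 | (1S,2S,14S)-1,2-epoxy-14-ol | Br/C=C(C)/CC[C@H](O)[C@]1(C)O[C@H]1CCC(C)(O)/C=C/[C@](O)(C(=O)OC)[C@@H](C)C(=O)OC(C)(C)C | intermediate
17 | C9 α-hydroxy aldehyde | Br/C=C(C)/CC[C@H](O)[C@]1(C)O[C@H]1CCC(C)(O)/C=C/[C@](O)(C=O)[C@@H](C)C(=O)OC(C)(C)C | intermediate
18 | 6-chloro-7,19-olide aldehyde | Br/C=C(C)/CC[C@H](O)[C@]1(C)O[C@H]1CCC(C)(O)[C@H](Cl)[C@@H]1OC(=O)[C@H](C)[C@@]1(O)C=O | intermediate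
19 | 14-membered 1,2-epoxy-cembranolide | CC1(O)CC[C@@H]2O[C@@]2(C)[C@@H](O)CC/C(C)=C/[C@H](O)[C@]2(O)[C@@H](C)C(=O)O[C@H]2[C@H]1Cl | intermediate
20 | briarane pentaol | CC1(O)CC[C@H](O)[C@@]2(C)[C@@H](O)CCC(=C)[C@@H]2[C@H](O)[C@]2(O)[C@@H](C)C(=O)O[C@H]2[C@H]1Cl | intermediate
21 | 2,9,14-triacetate | CC1(O)CC[C@H](OC(C)=O)[C@@]2(C)[C@@H](OC(C)=O)CCC(=C)[C@@H]2[C@H](OC(C)=O)[C@]2(O)[C@@H](C)C(=O)O[C@H]2[C@H]1Cl | intermediate
22 | 5(16),11(20)-diene allylic chloride | C=C1CC[C@H](OC(C)=O)[C@@]2(C)[C@@H](OC(C)=O)CCC(=C)[C@@H]2[C@H](OC(C)=O)[C@]2(O)[C@@H](C)C(=O)O[C@H]2[C@H]1Cl | intermediate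
23 | CNP0104093.1 | C=C1CC[C@H](OC(C)=O)[C@@]2(C)[C@@H](OC(C)=O)CC[C@]3(CO3)[C@@H]2[C@H](OC(C)=O)[C@]2(O)[C@@H](C)C(=O)O[C@H]2[C@H]1Cl | target

**Totals**
- Total steps: 16.
- Longest linear sequence: 13 (steps 4–16, from dehydrolinalool).

**Three steps most likely to fail**

Step 13. The transannular closure may lose to early hydrogen abstraction or to β-elimination of the 14-oxygen. The fallback sets out from 19 and comes back at 20. The oxirane is deliberately isomerised with concentrated Cp2TiCl, where hydrogen abstraction outruns cyclisation, to the 1(15)-en-2-ol macrocycle F1. The same C1 radical is then regenerated in a different way, by metal-hydride hydrogen-atom transfer to the 1,1-disubstituted alkene (Co(salen)Cl cat., PhSiH3, benzene). This is a radical cycloisomerisation in which cobalt takes the C20 hydrogen back after the C1–C10 closure.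

Step 12. The ring closure may give the wrong C9 epimer. The fallback sets out from 18 and comes back at 19. The chromium closure is accepted as it comes, including the 9-epimeric macrocycle F2. Only the allylic carbinol is oxidised with MnO2, which gives the macrocyclic 9-oxo enone F3. C9 is then set by reagent control with (R)-Me-CBS and catecholborane, where the quaternary C8 side acts as the large group and 9S results. The stereocentre is thereby made by ketone reduction and not during C–C bond formation.

Step 15. The elimination may give the endocyclic 4-ene or the vinyl chloride, or may attack 8-OH. The fallback sets out from 21 and comes back at 22. Ag2O in MeCN closes the chlorohydrin to the 5,6-epoxide F4 with inversion at C6. Cp2TiCl (2.2 equiv) opens it to the C5 radical, which ends as the exocyclic alkene and gives the 6-hydroxy-5(16)-ene F5. PPh3 and hexachloroacetone then replace OH by Cl with a second inversion, which restores the C6 configuration.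

**Further compounds**
F1 | step 13 | 1(15)-en-2-ol macrocycle | CC1(O)CC[C@H](O)C(=C)[C@@H](O)CC/C(C)=C/[C@H](O)[C@]2(O)[C@@H](C)C(=O)O[C@H]2[C@H]1Cl
F2 | step 12 | 9-epimeric macrocycle | CC1(O)CC[C@@H]2O[C@@]2(C)[C@@H](O)CC/C(C)=C/[C@@H](O)[C@]2(O)[C@@H](C)C(=O)O[C@H]2[C@H]1Cl
F3 | step 12 | macrocyclic 9-oxo enone | CC1(O)CC[C@@H]2O[C@@]2(C)[C@@H](O)CC/C(C)=C/C(=O)[C@]2(O)[C@@H](C)C(=O)O[C@H]2[C@H]1Cl
F4 | step 15 | 5,6-epoxide triacetate | CC12CC[C@H](OC(C)=O)[C@@]3(C)[C@@H](OC(C)=O)CCC(=C)[C@@H]3[C@H](OC(C)=O)[C@]3(O)[C@@H](C)C(=O)O[C@H]3[C@@H]1O2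
F5 | step 15 | 6-hydroxy-5(16)-ene triacetate | C=C1CC[C@H](OC(C)=O)[C@@]2(C)[C@@H](OC(C)=O)CCC(=C)[C@@H]2[C@H](OC(C)=O)[C@]2(O)[C@@H](C)C(=O)O[C@H]2[C@@H]1O
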